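**Plan**

- Retrosynthesis: the acetate and the lactone bond O1–C2 are cut first. The benzene ring of the coumarin is then opened at C8–C8a, C6–C7 and C4a–C8a, which gives ynol ether 11 and dienyl diazo ketone 17. Ring A is cut at C1–C6 back to an epoxide of neryl acetate.
- Forward: ring A is closed first (cationic epoxy-olefin cyclisation), the benzene ring second (benzannulation) and the pyranone last (photo-lactonisation). The two-carbon ynol unit joins ring A to the arene.
- Enabling feature: in the coumarin benzene ring (C4a, C5, C6, C7, C8, C8a) the ether oxygen on C7 and the ring oxygen on C8a are meta across unsubstituted C8, and C4a, ortho to C8a, carries the C3–C4 arm. A vinylketene and an alkoxyalkyne deliver exactly this resorcinol monoether pattern.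
- Stereochemistry: C5 (R) comes from a Shi epoxidation. C1 (R) is set trans to it by the Z alkene geometry in a chair-like cyclisation. No later step touches either centre.

Key step: step 10

Remark: ring A is numbered C1 (CH carrying CH2O), C2 (C–CH3), C3 (=CH), C4 (CH2), C5 (CH–O), C6 (C(CH3)2), and the target is the trans-(1R,5R) isomer. The ester alkyl of the dienoate arm leaves as alcohol on lactonisation, so the ethyl ester is used because its aldehyde precursor is commercial.

**Step 1**
Reactants: 1 neryl acetate [(2Z)-3,7-dimethylocta-2,6-dien-1-yl acetate]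
Product: 2 (R)-6,7-epoxyneryl acetate [(2Z)-5-[(2R)-3,3-dimethyloxiran-2-yl]-3-methylpent-2-en-1-yl acetate]
Conditions: KHSO5 (as 2KHSO5·KHSO4·K2SO4), D-fructose-derived ketone catalyst of the Shi epoxidation (1,2:4,5-di-O-isopropylidene-β-D-erythro-2,3-hexodiulo-2,6-pyranose, 30 mol %), K2CO3, Bu4NHSO4 (cat.), MeCN/CH2(OMe)2, aq. Na2B4O7 buffer, 0 °C
Reagents that add atoms: potassium peroxymonosulfate, [K+].[O-]S(=O)(=O)OO
Why: Shi asymmetric epoxidation, in which the chiral dioxirane should oxidise the electron-rich terminal alkene in preference to the 2,3-alkene deactivated by the allylic acetate and, through its spiro transition state, deliver oxygen to the face that makes the oxirane CH carbon R (the future C5).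

**Step 2**
Reactants: 2 (R)-6,7-epoxyneryl acetate
Product: 3 [(1R,5R)-5-hydroxy-2,6,6-trimethylcyclohex-2-en-1-yl]methyl acetate (OH and CH2OAc trans)
Conditions: ZrCl4, CH2Cl2, −20 °C → rt
Reagents that add atoms: none
Why: Lewis acid-promoted cationic epoxy-olefin cyclisation, in which the Z alkene should open the activated epoxide anti at its tertiary carbon through a chair-like transition state with the C5–O bond equatorial and the acetoxymethyl group (cis to the tether on the Z alkene) axial, so that C1 is set trans to the retained C5 oxygen; the C2 cation then loses the axial C3 proton to give the ring alkene, the C1 hydrogen being equatorial and poorly aligned.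

**Step 3**
Reactants: 3 trans-hydroxy acetate
Product: 4 [(1R,5R)-5-(tert-butyldimethylsilyloxy)-2,6,6-trimethylcyclohex-2-en-1-yl]methyl acetate
Conditions: TBSOTf, 2,6-lutidine, CH2Cl2, −78 → 0 °C
Reagents that add atoms: tert-butyldimethylsilyl trifluoromethanesulfonate, CC(C)(C)[Si](C)(C)OS(=O)(=O)C(F)(F)F
Why: Silyl ether formation with the silyl triflate, which is reactive enough for the hindered secondary alcohol next to the quaternary carbon and gives an ether that should withstand KH and n-BuLi.

**Step 4**
Reactants: 4 silyl ether acetate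
Product: 5 [(1R,5R)-5-(tert-butyldimethylsilyloxy)-2,6,6-trimethylcyclohex-2-en-1-yl]methanol
Conditions: K2CO3 (cat.), MeOH, rt
Reagents that add atoms: none
Why: Base-catalysed methanolysis (transesterification) should free the primary alcohol and leave the secondary silyl ether and both stereocentres untouched.

**Step 5**
Reactants: 5 ring A alcohol; 6 trichloroethylene
Product: 8 (E)-1,2-dichloroethenyl [(1R,5R)-5-(tert-butyldimethylsilyloxy)-2,6,6-trimethylcyclohex-2-en-1-yl]methyl ether, via potassium alkoxide 7 (not isolated)
Conditions: KH, THF, 0 °C; then 6, −50 °C → rt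
Reagents that add atoms: none
Why: The potassium alkoxide dehydrochlorinates trichloroethylene to dichloroacetylene and adds to it in anti fashion, the established alkoxide–trichloroethylene route to (E)-1,2-dichlorovinyl ethers.

**Step 6**
Reactants: 8 dichlorovinyl ether
Product: 11 ethynyl [(1R,5R)-5-(tert-butyldimethylsilyloxy)-2,6,6-trimethylcyclohex-2-en-1-yl]methyl ether, via chloroethynyl ether 9 (not isolated), via lithium acetylide 10 (not isolated)
Conditions: n-BuLi (2.5 equiv), THF, −78 → −40 °C; MeOH, −78 °C
Reagents that add atoms: none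
Why: Deprotonation with β-elimination of chloride, chlorine–lithium exchange on the chloroalkyne and a cold methanol quench form the known elimination–exchange conversion of dichlorovinyl ethers into terminal ynol ethers.

**Step 7**
Reactants: 12 ethyl (E)-4-oxobut-2-enoate; 13 1-(triphenyl-λ5-phosphanylidene)propan-2-one
Product: 14 ethyl (2E,4E)-6-oxohepta-2,4-dienoate
Conditions: CH2Cl2, rt
Reagents that add atoms: none
Why: Wittig olefination with a ketone-stabilised ylide, which should give the new alkene E and leave the existing E enoate unchanged.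

**Step 8**
Reactants: 14 dienone ester
Product: 16 ethyl (2E,4E)-8,8,8-trifluoro-6,8-dioxoocta-2,4-dienoate (enolised 1,3-diketone), via lithium enolate 15 (not isolated)
Conditions: LiN(SiMe3)2, THF, −78 °C; CF3CO2CH2CF3, −78 °C; aq. HCl
Reagents that add atoms: 2,2,2-trifluoroethyl trifluoroacetate, FC(F)(F)COC(=O)C(F)(F)F
Why: Kinetic deprotonation of the only enolisable position (the methyl ketone) and Claisen-type C-trifluoroacetylation activate the ketone for diazo transfer, which avoids an acid chloride–diazoalkane step that the electron-poor diene would not tolerate.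

**Step 9**
Reactants: 16 trifluoroacetyl ketone
Product: 17 ethyl (2E,4E)-7-diazo-6-oxohepta-2,4-dienoate
Conditions: MsN3, Et3N, H2O, MeCN, rt
Reagents that add atoms: methanesulfonyl azide, CS(=O)(=O)N=[N+]=[N-]
Why: Detrifluoroacetylative diazo transfer, in which the sulfonyl azide hands N2 to the activated methylene and the trifluoroacetyl group leaves on the sulfonamide, the standard entry to α,β-unsaturated α′-diazo ketones.

**Step 10**
Reactants: 11 ring A ynol ether; 17 dienyl diazo ketone
Product: 22 ethyl (2E)-3-[2-hydroxy-4-{[(1R,5R)-5-(tert-butyldimethylsilyloxy)-2,6,6-trimethylcyclohex-2-en-1-yl]methoxy}phenyl]prop-2-enoate, via Wolff ketene 18 (not isolated), via alkoxycyclobutenone 19 (not isolated), via alkoxy dienylketene 20 (not isolated), via cyclohexadienone 21 (not isolated)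
Conditions: 11 (1.0 equiv), 17 (1.3 equiv, in portions), hν (blue LEDs, 450 nm), ClCH2CH2Cl, rt; then 80 °C
Reagents that add atoms: none
Why: Light expels N2 from 17 with Wolff rearrangement to the (E,E)-configured ketene 18, whose C=C=O unit should add [2+2] to the electron-rich ynol ether 11, the nucleophilic terminal alkyne carbon bonding to the ketene carbonyl carbon (C8–C8a) and the oxygen-bearing carbon to the former diazo carbon (C6–C7), to give 3-alkoxycyclobutenone 19. On warming, 19 opens by conrotatory 4π electrocyclic cleavage of the transient C6–C8a bond to dienylketene 20, which closes the benzene ring by a thermally allowed disrotatory 6π electrocyclisation (C4a–C8a) to cyclohexadienone 21, and enolisation gives phenol 22. The closest known reaction type is the photochemical Wolff variant of the Danheiser benzannulation of unsaturated diazo ketones with alkoxy- and siloxyalkynes, which gives resorcinol monoethers. No stereocentre is created, because the sp3 carbons of 19 and 21 end up aromatic and C1 and C5 of ring A are remote and untouched. The step needs the regiochemistry that places the ether oxygen meta to the new phenol, which the polarisation of the ynol ether secures, and it needs 18 to be trapped before it cyclises on itself, which the E geometry of its 4,5-alkene (the chain end cannot reach the ketene carbon) and the long-wavelength light (absorbed by the diazo ketone only) secure.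

**Step 11**
Reactants: 22 (E)-2-hydroxycinnamate
Product: 24 7-{[(1R,5R)-5-(tert-butyldimethylsilyloxy)-2,6,6-trimethylcyclohex-2-en-1-yl]methoxy}-2H-chromen-2-one, via Z-cinnamate 23 (not isolated)
Conditions: hν (365 nm), MeCN (dilute), rt
Reagents that add atoms: none
Why: E-to-Z photoisomerisation of the cinnamate brings the ester next to the phenol, and the Z isomer should lactonise by intramolecular transesterification with loss of ethanol, as in the light-triggered release of alcohols from o-hydroxycinnamates, which closes the pyranone ring.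

**Step 12**
Reactants: 24 silyl-protected coumarin ether
Product: 25 7-{[(1R,5R)-5-hydroxy-2,6,6-trimethylcyclohex-2-en-1-yl]methoxy}-2H-chromen-2-one
Conditions: HF·pyridine, THF, 0 °C → rt
Reagents that add atoms: none
Why: Fluoride-mediated cleavage of the Si–O bond under mildly acidic conditions, which the lactone, the aryl alkyl ether and the ring alkene should tolerate.

**Step 13**
Reactants: 25 secondary alcohol
Product: 26 (1R,5R)-5-{[(2-oxo-2H-chromen-7-yl)oxy]methyl}-4,6,6-trimethylcyclohex-3-en-1-yl acetate (target)
Conditions: Ac2O, pyridine, DMAP (cat.), CH2Cl2, rt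
Reagents that add atoms: acetic anhydride, CC(=O)OC(C)=O
Why: DMAP-catalysed acylation of the hindered secondary alcohol proceeds at oxygen, so the C5 configuration is kept.

**Compound list**

1 | neryl acetate, (2Z)-3,7-dimethylocta-2,6-dien-1-yl acetate | CC(=O)OC/C=C(C)\CCC=C(C)C | starting material
2 | (2Z)-5-[(2R)-3,3-dimethyloxiran-2-yl]-3-methylpent-2-en-1-yl acetate | CC(=O)OC/C=C(C)\CC[C@H]1OC1(C)C | intermediate
3 | [(1R,5R)-5-hydroxy-2,6,6-trimethylcyclohex-2-en-1-yl]methyl acetate | O[C@@H]1CC=C(C)[C@@H](COC(C)=O)C1(C)C | intermediate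
4 | [(1R,5R)-5-(tert-butyldimethylsilyloxy)-2,6,6-trimethylcyclohex-2-en-1-yl]methyl acetate | CC(C)(C)[Si](C)(C)O[C@@H]1CC=C(C)[C@@H](COC(C)=O)C1(C)C | intermediate
5 | [(1R,5R)-5-(tert-butyldimethylsilyloxy)-2,6,6-trimethylcyclohex-2-en-1-yl]methanol | CC(C)(C)[Si](C)(C)O[C@@H]1CC=C(C)[C@@H](CO)C1(C)C | intermediate
6 | trichloroethylene | ClC=C(Cl)Cl | starting material
7 | potassium alkoxide of 5 | CC(C)(C)[Si](C)(C)O[C@@H]1CC=C(C)[C@@H](C[O-])C1(C)C.[K+] | intermediate (not isolated)
8 | (E)-1,2-dichloroethenyl ether of 5 | CC(C)(C)[Si](C)(C)O[C@@H]1CC=C(C)[C@@H](CO/C(Cl)=C\Cl)C1(C)C | intermediate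
9 | chloroethynyl ether of 5 | CC(C)(C)[Si](C)(C)O[C@@H]1CC=C(C)[C@@H](COC#CCl)C1(C)C | intermediate (not isolated)
10 | lithium acetylide of the ethynyl ether of 5 | CC(C)(C)[Si](C)(C)O[C@@H]1CC=C(C)[C@@H](COC#C[Li])C1(C)C | intermediate (not isolated)
11 | ethynyl [(1R,5R)-5-(tert-butyldimethylsilyloxy)-2,6,6-trimethylcyclohex-2-en-1-yl]methyl ether | CC(C)(C)[Si](C)(C)O[C@@H]1CC=C(C)[C@@H](COC#C)C1(C)C | intermediate
12 | ethyl (E)-4-oxobut-2-enoate | CCOC(=O)/C=C/C=O | starting material
13 | 1-(triphenyl-λ5-phosphanylidene)propan-2-one | CC(=O)C=P(c1ccccc1)(c1ccccc1)c1ccccc1 | starting material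
14 | ethyl (2E,4E)-6-oxohepta-2,4-dienoate | CCOC(=O)/C=C/C=C/C(C)=O | intermediate
15 | lithium enolate of 14 (methyl side) | CCOC(=O)/C=C/C=C/C(=C)[O-].[Li+] | intermediate (not isolated)
16 | ethyl (2E,4E)-8,8,8-trifluoro-6,8-dioxoocta-2,4-dienoate | CCOC(=O)/C=C/C=C/C(=O)CC(=O)C(F)(F)F | intermediate
17 | ethyl (2E,4E)-7-diazo-6-oxohepta-2,4-dienoate | CCOC(=O)/C=C/C=C/C(=O)C=[N+]=[N-] | intermediate
18 | ethyl (2E,4E)-7-oxohepta-2,4,6-trienoate (ketene) | CCOC(=O)/C=C/C=C/C=C=O | intermediate (not isolated)
19 | ethyl (2E,4E)-5-[2-(ring A methoxy)-4-oxocyclobut-2-en-1-yl]penta-2,4-dienoate, ring A as in 5, new ring carbon unassigned | CC(C)(C)[Si](C)(C)O[C@@H]1CC=C(C)[C@@H](COC2=CC(=O)C2/C=C/C=C/C(=O)OCC)C1(C)C | intermediate (not isolated)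
20 | ethyl (2E,4E,6E)-7-(ring A methoxy)-9-oxonona-2,4,6,8-tetraenoate (ketene), ring A as in 5 | CC(C)(C)[Si](C)(C)O[C@@H]1CC=C(C)[C@@H](CO/C(C=C=O)=C/C=C/C=C/C(=O)OCC)C1(C)C | intermediate (not isolated)
21 | ethyl (2E)-3-[4-(ring A methoxy)-6-oxocyclohexa-2,4-dien-1-yl]prop-2-enoate, ring A as in 5, new ring carbon unassigned | CC(C)(C)[Si](C)(C)O[C@@H]1CC=C(C)[C@@H](COC2=CC(=O)C(/C=C/C(=O)OCC)C=C2)C1(C)C | intermediate (not isolated)
22 | ethyl (2E)-3-[2-hydroxy-4-{[(1R,5R)-5-(tert-butyldimethylsilyloxy)-2,6,6-trimethylcyclohex-2-en-1-yl]methoxy}phenyl]prop-2-enoate | CC(C)(C)[Si](C)(C)O[C@@H]1CC=C(C)[C@@H](COc2ccc(/C=C/C(=O)OCC)c(O)c2)C1(C)C | intermediate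
23 | (2Z) isomer of 22 | CC(C)(C)[Si](C)(C)O[C@@H]1CC=C(C)[C@@H](COc2ccc(/C=C\C(=O)OCC)c(O)c2)C1(C)C | intermediate (not isolated)
24 | 7-{[(1R,5R)-5-(tert-butyldimethylsilyloxy)-2,6,6-trimethylcyclohex-2-en-1-yl]methoxy}-2H-chromen-2-one | CC(C)(C)[Si](C)(C)O[C@@H]1CC=C(C)[C@@H](COc2ccc3ccc(=O)oc3c2)C1(C)C | intermediate
25 | 7-{[(1R,5R)-5-hydroxy-2,6,6-trimethylcyclohex-2-en-1-yl]methoxy}-2H-chromen-2-one | O[C@@H]1CC=C(C)[C@@H](COc2ccc3ccc(=O)oc3c2)C1(C)C | intermediate
26 | (1R,5R)-5-{[(2-oxo-2H-chromen-7-yl)oxy]methyl}-4,6,6-trimethylcyclohex-3-en-1-yl acetate | CC(=O)O[C@@H]1CC=C(C)[C@@H](COc2ccc3ccc(=O)oc3c2)C1(C)C | target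

**Step count**

Total: 13 steps. Longest linear sequence: 10 steps (steps 1–6, then 10–13); the diazo ketone branch is steps 7–9.

**Steps most likely to fail**

Step 10. Trapping of the short-lived ketene by the ynol ether may lose out to ketene dimerisation, to acylation of the phenol as it forms, or to light-induced E-to-Z isomerisation followed by self-cyclisation of the ketene. The ynol ether may also fragment by retro-ene loss of ketene in the warm phase. The fallback gives up the benzannulation and sets out from alcohol 5. A Mitsunobu etherification (PPh3, DIAD, toluene, 0 °C → rt) with commercial umbelliferone (7-hydroxy-2H-chromen-2-one, Oc1ccc2ccc(=O)oc2c1) forms the aryl ether directly and comes back to the route at coumarin 24. It makes no new compound (F0).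

Step 2. The chair-like folding that puts the acetoxymethyl group axial may be eroded by a boat-like folding, which would lower the trans selectivity. The tertiary cation may also lose a methyl proton (exocyclic alkene) or be diverted by acetate participation or hydride shift. The fallback sets out from epoxide 2 and replaces the cation by a radical. Cp2TiCl (trivalent titanium, made from Cp2TiCl2 and Mn dust; THF, rt) opens the epoxide homolytically, and the tertiary radical cyclises in the 6-endo mode onto the Z alkene and ends by β-hydride elimination. This should give [(1R,3R)-3-hydroxy-2,2-dimethyl-6-methylidenecyclohexyl]methyl acetate F1. Silylation (TBSOTf, 2,6-lutidine) gives its silyl ether, [(1R,3R)-3-(tert-butyldimethylsilyloxy)-2,2-dimethyl-6-methylidenecyclohexyl]methyl acetate F2. RhCl3·3H2O in hot ethanol then moves the exocyclic alkene into the ring toward the unhindered CH2, and the fallback comes back at silyl ether 4.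

Step 6. The terminal ynol ether may be lost by hydration to the acetate ester or by decomposition during work-up and chromatography. The fallback sets out from lithium acetylide 10, which is quenched with Me3SiCl instead of methanol to give the more robust 2-(trimethylsilyl)ethynyl ether of 5 F3. Benzannulation of this with 17 under the conditions of step 10 should place silicon on the carbon between the two oxygens, giving ethyl (2E)-3-[2-hydroxy-3-(trimethylsilyl)-4-(ring A methoxy)phenyl]prop-2-enoate F4. Ipso-protodesilylation of this doubly activated arylsilane (CF3CO2H, CH2Cl2, 0 °C) comes back to the route at phenol 22.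

**Further compounds**

F0 | step 10 | none | none
F1 | step 2 | [(1R,3R)-3-hydroxy-2,2-dimethyl-6-methylidenecyclohexyl]methyl acetate | O[C@@H]1CCC(=C)[C@@H](COC(C)=O)C1(C)C
F2 | step 2 | [(1R,3R)-3-(tert-butyldimethylsilyloxy)-2,2-dimethyl-6-methylidenecyclohexyl]methyl acetate | CC(C)(C)[Si](C)(C)O[C@@H]1CCC(=C)[C@@H](COC(C)=O)C1(C)C
F3 | step 6 | 2-(trimethylsilyl)ethynyl [(1R,5R)-5-(tert-butyldimethylsilyloxy)-2,6,6-trimethylcyclohex-2-en-1-yl]methyl ether | CC(C)(C)[Si](C)(C)O[C@@H]1CC=C(C)[C@@H](COC#C[Si](C)(C)C)C1(C)C
F4 | step 6 | ethyl (2E)-3-[2-hydroxy-3-(trimethylsilyl)-4-{[(1R,5R)-5-(tert-butyldimethylsilyloxy)-2,6,6-trimethylcyclohex-2-en-1-yl]methoxy}phenyl]prop-2-enoate | CC(C)(C)[Si](C)(C)O[C@@H]1CC=C(C)[C@@H](COc2ccc(/C=C/C(=O)OCC)c(O)c2[Si](C)(C)C)C1(C)C
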